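The ten-membered ring is never closed end to end. Because the oxygen-bearing C6 lies 1,5 to C10, the ester-bearing carbon of the ring-cis C1=C10 enoate, a temporary C6–C10 bond folds the carbocycle into a cyclopentane (C6–C10) cis-fused to a cycloheptene (C10, C1–C6) in which C4=C5 can only be cis. In step 16 the C6 alkoxide expels the C1 mesylate: one Grob fragmentation cuts C6–C10 and delivers the C6 ketone, the C1=C10 enoate and the ten-membered ring. The precursor is a cis-hydroazulene with tertiary C6–OH, C10 ester, C1 mesylate and the tartrate-derived C7–C9 triad, C11–C13 being carried as a malonate.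

Key step: step 16

Remarks on the chemistry (assumptions and design choices):
- Germacrane numbering (C1–C15) is kept for every intermediate, also monocyclic and open-chain ones.
- Aldehyde 7 is the E isomer under the sequence rules: iodine is cis to the C3 chain and trans to CH2OSi, which is what a cis C4=C5 inside the seven-membered ring requires.
- Assumption: di-tert-butyl oxomalonate 21 is a catalogue reagent.
- β-Keto acid 16 and esters 17 and 18 are drawn as the C10 epimer with the carboxyl trans to O9; C10 is enolisable and is fixed in step 11.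
- O9 carries the ether (PMB) and O8 the silyl group (TBS), because only O9 is cis-1,3 to the C6 alkoxide of the key step, where a silyl group could migrate.
- C11–C13 are carried as a di-tert-butyl malonate. This removes the 3-oxido-1,5-diene (anionic oxy-Cope path) and the allylic, acidified C7–H that a 2-propenyl group would bring, and it allows C7 to be set by hydride delivery. The carboxyl carbon at C13 is later exchanged for a formaldehyde carbon (step 19).

Step 1
Reactants: 1 prop-2-yn-1-ol
Product: 2 tert-butyl(diphenyl)(prop-2-yn-1-yloxy)silane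
Conditions: TBDPSCl, imidazole, CH2Cl2, 0 → 23 °C
Reagents that add atoms: tert-butyl(chloro)diphenylsilane CC(C)(C)[Si](Cl)(c1ccccc1)c1ccccc1
Why: Silylation of a primary alcohol; the bulky, weakly coordinating silyl ether is chosen to favour branched carbocupration in step 2.

Step 2
Reactants: 3 2-(2-bromoethyl)-1,3-dioxolane; 2 tert-butyl(diphenyl)(prop-2-yn-1-yloxy)silane
Product: 6 2-[(3E)-3-{[tert-butyl(diphenyl)silyl]oxymethyl}-4-iodobut-3-en-1-yl]-1,3-dioxolane, via Grignard reagent 4 (not isolated), via alkenylcopper 5 (not isolated)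
Conditions: Mg, THF, 25 °C; CuBr·SMe2, Et2O/Me2S, −45 °C; 2, −25 °C; I2, THF, −78 → 0 °C
Reagents that add atoms: iodine II
Why: Normant carbocupration adds the alkylcopper syn across the terminal alkyne with carbon at the internal position, and iodinolysis with retention leaves iodine cis to the new chain.

Step 3
Reactants: 6 2-[(3E)-3-{[tert-butyl(diphenyl)silyl]oxymethyl}-4-iodobut-3-en-1-yl]-1,3-dioxolane
Product: 7 (4E)-4-{[tert-butyl(diphenyl)silyl]oxymethyl}-5-iodopent-4-enal
Conditions: 2 M HCl, THF, 23 °C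
Reagents that add atoms: water O
Why: Acid-catalysed acetal hydrolysis; the silyl ether and the alkenyl iodide are stable to dilute acid.

Step 4
Reactants: 8 diethyl (2R,3R)-tartrate
Product: 9 diethyl (2R,3R)-2-hydroxy-3-[(4-methoxybenzyl)oxy]succinate
Conditions: Ag2O, PMBCl, n-Bu4NI (cat.), CH2Cl2, 23 °C
Reagents that add atoms: 4-methoxybenzyl chloride COc1ccc(CCl)cc1
Why: Silver-oxide-mediated mono-etherification (Williamson type without strong base); the two hydroxyls are equivalent by C2 symmetry, so one mono-ether results and the α-centres are not epimerised.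

Step 5
Reactants: 9 diethyl (2R,3R)-2-hydroxy-3-[(4-methoxybenzyl)oxy]succinate
Product: 10 diethyl (2R,3R)-2-[(4-methoxybenzyl)oxy]-3-(triethylsilyloxy)succinate
Conditions: TESCl, imidazole, CH2Cl2, 0 °C
Reagents that add atoms: chlorotriethylsilane CC[Si](Cl)(CC)CC
Why: Silylation; a temporary, acid-labile group for O8 that is removed in step 8.

Step 6
Reactants: 10 diethyl (2R,3R)-2-[(4-methoxybenzyl)oxy]-3-(triethylsilyloxy)succinate
Product: 11 (2S,3S)-2-[(4-methoxybenzyl)oxy]-3-(triethylsilyloxy)butane-1,4-diol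
Conditions: LiBH4, Et2O, 0 °C
Reagents that add atoms: none
Why: Borohydride reduction of both esters to primary alcohols; the stereocentres are not involved (the descriptors change only through priorities).

Step 7
Reactants: 11 (2S,3S)-2-[(4-methoxybenzyl)oxy]-3-(triethylsilyloxy)butane-1,4-diol
Product: 12 (2R,3R)-1,4-diiodo-2-[(4-methoxybenzyl)oxy]-3-(triethylsilyloxy)butane
Conditions: I2, PPh3, imidazole, CH2Cl2, 0 → 23 °C
Reagents that add atoms: iodine II
Why: Appel-type iodination of two primary alcohols under near-neutral conditions.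

Step 8
Reactants: 12 (2R,3R)-1,4-diiodo-2-[(4-methoxybenzyl)oxy]-3-(triethylsilyloxy)butane; 13 p-toluenesulfonylmethyl isocyanide
Product: 15 (3S,4S)-3-hydroxy-4-[(4-methoxybenzyl)oxy]cyclopentanone, via isocyanide adduct 14 (not isolated)
Conditions: NaH, DMSO/Et2O, 0 → 23 °C; then conc. HCl, Et2O/CH2Cl2, 0 °C
Reagents that add atoms: water O
Why: TosMIC ketone synthesis (van Leusen): double alkylation of the acyl-anion equivalent closes the five-membered ring at C6 without regiochemical ambiguity, and the acid that unmasks the ketone also removes the TES group.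

Step 9
Reactants: 15 (3S,4S)-3-hydroxy-4-[(4-methoxybenzyl)oxy]cyclopentanone
Product: 17 methyl 4-hydroxy-5-[(4-methoxybenzyl)oxy]-2-oxocyclopentane-1-carboxylate (ester on C10; O8 and O9 trans), via β-keto acid 16 (not isolated)
Conditions: LiN(i-Pr)2 (2.2 equiv), THF, −78 °C; CO2; 1 M HCl, 0 °C; then TMSCHN2, PhMe/MeOH, 0 °C
Reagents that add atoms: carbon dioxide O=C=O; (trimethylsilyl)diazomethane C[Si](C)(C)C=[N+]=[N-]
Why: Enolate carboxylation then diazoalkane esterification; the C8 lithium alkoxide forms first, so the second deprotonation occurs at C10, remote from the alkoxide, which places the ester next to C9–OPMB.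

Step 10
Reactants: 17 methyl 4-hydroxy-5-[(4-methoxybenzyl)oxy]-2-oxocyclopentane-1-carboxylate
Product: 18 methyl 4-(tert-butyldimethylsilyloxy)-5-[(4-methoxybenzyl)oxy]-2-oxocyclopentane-1-carboxylate
Conditions: TBSCl, imidazole, DMAP (cat.), DMF, 23 °C
Reagents that add atoms: tert-butyl(chloro)dimethylsilane CC(C)(C)[Si](C)(C)Cl
Why: Silylation of the C8 hydroxyl; a bulky, poor leaving group is wanted there for steps 13, 14 and 16.

Step 11
Reactants: 18 methyl 4-(tert-butyldimethylsilyloxy)-5-[(4-methoxybenzyl)oxy]-2-oxocyclopentane-1-carboxylate; 7 (4E)-4-{[tert-butyl(diphenyl)silyl]oxymethyl}-5-iodopent-4-enal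
Product: 19 aldol adduct: C10-quaternary β-keto ester carrying the C1 carbinol chain (C1 chain trans to O9; C1–OH syn to the ester)
Conditions: TiCl4, Et3N, CH2Cl2, −78 °C; then 7
Reagents that add atoms: none
Why: Titanium-enolate aldol addition of the chelated β-keto ester through a closed chair transition state; the aldehyde approaches C10 anti to the vicinal C9–OPMB (sets C10) and its chain sits equatorial (sets C1), and the strong titanium aldolate suppresses retro-aldol.

Step 12
Reactants: 19 aldol adduct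
Product: 20 C1 mesylate of 19
Conditions: MsCl, Et3N, DMAP (cat.), CH2Cl2, 0 °C
Reagents that add atoms: methanesulfonyl chloride CS(=O)(=O)Cl
Why: Sulfonylation with retention at C1; capping the carbinol also blocks retro-aldol in the base steps that follow.

Step 13
Reactants: 20 C1 mesylate; 21 di-tert-butyl oxomalonate
Product: 23 C7 alkylidene malonate (C7=C11), via aldol adduct 22 (not isolated)
Conditions: LiN(SiMe3)2, THF, −78 °C; 21; then SOCl2, pyridine, −78 → 0 °C
Reagents that add atoms: none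
Why: Aldol condensation: C7 is the only enolisable position (C10 is quaternary), the non-enolisable tricarbonyl electrophile adds cleanly, and the chlorosulfite is eliminated towards the acidic C7–H.

Step 14
Reactants: 23 C7 alkylidene malonate
Product: 24 C7 malonate, malonyl group cis to C8–OTBS
Conditions: Hantzsch ester, CH2Cl2, 23 °C
Reagents that add atoms: none
Why: Transfer hydrogenation (conjugate reduction) of an alkylidene malonate: hydride adds to C7, the β-carbon of the malonate, on the face opposite C8–OTBS, which allylic strain with the ester holds pseudo-axial, so C11 ends cis to O8 under neutral, non-epimerising conditions.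

Step 15
Reactants: 24 C7 malonate
Product: 25 cis-fused 6-hydroxy-1-mesyloxy hydroazulene ester (bicyclo[5.3.0]dec-4-ene; C6–OH cis to the C10 ester)
Conditions: CrCl2 (6 equiv), NiCl2 (2 mol %), DMSO/THF, 23 → 45 °C
Reagents that add atoms: none
Why: Nozaki–Hiyama–Kishi reaction: the alkenyl iodide becomes an alkenylchromium that adds intramolecularly to the C6 ketone from the face of the C10 side chain, which enforces the cis ring fusion; ester, mesylate and malonate are tolerated.

Step 16
Reactants: 25 cis-fused 6-hydroxy-1-mesyloxy hydroazulene ester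
Product: 26 ten-membered 1(10),4-dien-6-one with C10 methyl ester, C9–OPMB, C8–OTBS and C7 malonate
Conditions: KN(SiMe3)2 (2.1 equiv), THF, −78 °C; AcOH quench at −78 °C
Reagents that add atoms: none
Why: KN(SiMe3)2 first removes the malonate C–H and then the tertiary C6–OH proton; the C6 alkoxide pushes the C6–C10 σ-electrons into a new C10=C1 π-bond while the C1 mesylate leaves from the antiperiplanar position, a concerted Grob fragmentation of a 1,3-hydroxy sulfonate that the C10 ester assists by stabilising developing charge. The closest known reaction type is the alkoxide-induced fragmentation of bicyclic γ-sulfonyloxy alcohols to medium-ring unsaturated ketones. The ten-membered ring is not formed by an end-to-end closure: it appears when the fusion bond shared by the cyclopentane and the cycloheptene is cut, so no cyclisation mode applies. No stereocentre is created; C6 and C10 become trigonal and C7, C8 and C9 are untouched. The selectivity needed is the C1=C10 geometry (C2 cis to C9); it is secured because the mesylate is trans to the ester and cis to C9 on the seven-membered ring, so only the conformer with C1–O anti to C6–C10 fragments and it places C2 beside C9. Side paths are limited by design: no silyl group is cis-1,3 to the alkoxide, no vinyl group at C7 offers an oxy-Cope path, the potassium malonate next to C7 disfavours enolisation of the new ketone towards O8, and the cold quench limits retro-aldol equilibration.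

Step 17
Reactants: 26 ten-membered 1(10),4-dien-6-one
Product: 27 (6R)-allylic alcohol
Conditions: NaBH4, CeCl3·7H2O, MeOH, −78 °C
Reagents that add atoms: none
Why: Luche 1,2-reduction of the enone; hydride is expected to approach C6 from the ring periphery in the conformer with the C7 and C8 substituents pseudo-equatorial, giving the alcohol trans to C11 (if the other face is attacked, see the fallback).

Step 18
Reactants: 27 (6R)-allylic alcohol
Product: 29 trans-fused 6,12-lactone with C11 carboxylic acid, via hydroxy diacid 28 (not isolated)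
Conditions: TMSOTf, 2,6-lutidine, CH2Cl2, 0 °C; then 1 M HCl, THF, 23 °C
Reagents that add atoms: none
Why: Silyl-triflate cleavage of the tert-butyl esters (PMB, TBS and TBDPS ethers are kept) followed by acid-catalysed γ-lactonisation of the malonic acid onto C6–OH; C11 is epimerisable and is drawn as the trans isomer.

Step 19
Reactants: 29 lactone acid
Product: 30 α-methylene-γ-lactone (O9 PMB; O8 TBS; O15 TBDPS)
Conditions: 37% aq CH2O, Et2NH, THF, 23 °C; then NaOAc, AcOH, 50 °C
Reagents that add atoms: formaldehyde C=O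
Why: Decarboxylative Mannich methylenation of an α-carboxy lactone: aminomethylation at C11, then loss of CO2 and amine gives the exocyclic alkene without strong base.

Step 20
Reactants: 30 α-methylene-γ-lactone
Product: 31 C8 alcohol
Conditions: CSA (cat.), MeOH/CH2Cl2, 0 → 23 °C
Reagents that add atoms: none
Why: Acid-catalysed methanolysis of the secondary TBS ether; the primary TBDPS ether and the PMB ether are stable to these conditions.

Step 21
Reactants: 31 C8 alcohol
Product: 32 C8 isobutyrate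
Conditions: (i-PrCO)2O, Et3N, DMAP (cat.), CH2Cl2, 0 → 23 °C
Reagents that add atoms: isobutyric anhydride CC(C)C(=O)OC(=O)C(C)C
Why: DMAP-catalysed acylation of the only free hydroxyl.

Step 22
Reactants: 32 C8 isobutyrate
Product: 33 C9 alcohol
Conditions: DDQ, CH2Cl2/pH 7 buffer, 0 °C
Reagents that add atoms: none
Why: Oxidative cleavage of the PMB ether; esters, silyl ether and the alkenes are not affected.

Step 23
Reactants: 33 C9 alcohol
Product: 34 C9 acetate
Conditions: Ac2O, pyridine, DMAP (cat.), CH2Cl2, 0 °C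
Reagents that add atoms: acetic anhydride CC(=O)OC(C)=O
Why: Acetylation of the only free hydroxyl.

Step 24
Reactants: 34 C9 acetate
Product: 35 CNP0242134.2
Conditions: HF·pyridine, THF/pyridine, 0 → 23 °C
Reagents that add atoms: none
Why: Fluoride-mediated removal of the primary TBDPS ether under buffered, non-basic conditions that spare the three esters and the α-methylene lactone.

Compound list
1 | prop-2-yn-1-ol | C#CCO | starting material
2 | tert-butyl(diphenyl)(prop-2-yn-1-yloxy)silane | C#CCO[Si](c1ccccc1)(c1ccccc1)C(C)(C)C | intermediate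
3 | 2-(2-bromoethyl)-1,3-dioxolane | BrCCC1OCCO1 | starting material
4 | [2-(1,3-dioxolan-2-yl)ethyl]magnesium bromide | Br[Mg]CCC1OCCO1 | intermediate
5 | (E)-alkenylcopper, Cu on C5 cis to the dioxolanylethyl chain | [Cu]/C=C(/CO[Si](c1ccccc1)(c1ccccc1)C(C)(C)C)CCC1OCCO1 | intermediate
6 | 2-[(3E)-3-{[tert-butyl(diphenyl)silyl]oxymethyl}-4-iodobut-3-en-1-yl]-1,3-dioxolane | I/C=C(/CO[Si](c1ccccc1)(c1ccccc1)C(C)(C)C)CCC1OCCO1 | intermediate
7 | (4E)-4-{[tert-butyl(diphenyl)silyl]oxymethyl}-5-iodopent-4-enal (C1–C5, C15) | O=CCC/C(CO[Si](c1ccccc1)(c1ccccc1)C(C)(C)C)=C\I | intermediate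
8 | diethyl (2R,3R)-tartrate (diethyl L-tartrate) | CCOC(=O)[C@H](O)[C@@H](O)C(=O)OCC | starting material
9 | diethyl (2R,3R)-2-hydroxy-3-[(4-methoxybenzyl)oxy]succinate | CCOC(=O)[C@H](OCc1ccc(OC)cc1)[C@@H](O)C(=O)OCC | intermediate
10 | diethyl (2R,3R)-2-[(4-methoxybenzyl)oxy]-3-(triethylsilyloxy)succinate | CCOC(=O)[C@H](OCc1ccc(OC)cc1)[C@@H](O[Si](CC)(CC)CC)C(=O)OCC | intermediate
11 | (2S,3S)-2-[(4-methoxybenzyl)oxy]-3-(triethylsilyloxy)butane-1,4-diol | OC[C@H](OCc1ccc(OC)cc1)[C@@H](O[Si](CC)(CC)CC)CO | intermediate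
12 | (2R,3R)-1,4-diiodo-2-[(4-methoxybenzyl)oxy]-3-(triethylsilyloxy)butane | IC[C@H](OCc1ccc(OC)cc1)[C@@H](O[Si](CC)(CC)CC)CI | intermediate
13 | p-toluenesulfonylmethyl isocyanide (TosMIC) | [C-]#[N+]CS(=O)(=O)c1ccc(C)cc1 | starting material
14 | 1-isocyano-1-tosylcyclopentane with trans 3-OPMB and 4-OTES (both C6 epimers) | [C-]#[N+]C1(S(=O)(=O)c2ccc(C)cc2)C[C@H](OCc2ccc(OC)cc2)[C@@H](O[Si](CC)(CC)CC)C1 | intermediate
15 | (3S,4S)-3-hydroxy-4-[(4-methoxybenzyl)oxy]cyclopentanone (C6 ketone, C8–OH, C9–OPMB) | O=C1C[C@H](OCc2ccc(OC)cc2)[C@@H](O)C1 | intermediate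
16 | 4-hydroxy-5-[(4-methoxybenzyl)oxy]-2-oxocyclopentane-1-carboxylic acid (carboxyl on C10, trans to O9) | OC(=O)[C@H]1[C@H](OCc2ccc(OC)cc2)[C@@H](O)CC1=O | intermediate
17 | methyl 4-hydroxy-5-[(4-methoxybenzyl)oxy]-2-oxocyclopentane-1-carboxylate (O8/O9 trans; ester trans to O9) | COC(=O)[C@H]1[C@H](OCc2ccc(OC)cc2)[C@@H](O)CC1=O | intermediate
18 | methyl 4-(tert-butyldimethylsilyloxy)-5-[(4-methoxybenzyl)oxy]-2-oxocyclopentane-1-carboxylate | COC(=O)[C@H]1[C@H](OCc2ccc(OC)cc2)[C@@H](O[Si](C)(C)C(C)(C)C)CC1=O | intermediate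
19 | aldol adduct: cyclopentanone with quaternary C10 (ester cis to O9, C1 carbinol chain trans to O9), C8–OTBS, C9–OPMB, (E)-iodoalkene chain | COC(=O)[C@@]1([C@H](O)CC/C(CO[Si](c2ccccc2)(c2ccccc2)C(C)(C)C)=C\I)C(=O)C[C@H](O[Si](C)(C)C(C)(C)C)[C@H]1OCc3ccc(OC)cc3 | intermediate
20 | C1 mesylate of 19 | COC(=O)[C@@]1([C@H](OS(C)(=O)=O)CC/C(CO[Si](c2ccccc2)(c2ccccc2)C(C)(C)C)=C\I)C(=O)C[C@H](O[Si](C)(C)C(C)(C)C)[C@H]1OCc3ccc(OC)cc3 | intermediate
21 | di-tert-butyl oxomalonate | CC(C)(C)OC(=O)C(=O)C(=O)OC(C)(C)C | starting material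
22 | C7 aldol adduct of 20 (tertiary carbinol at C11, trans to O8) | COC(=O)[C@@]1([C@H](OS(C)(=O)=O)CC/C(CO[Si](c2ccccc2)(c2ccccc2)C(C)(C)C)=C\I)C(=O)[C@@H](C(O)(C(=O)OC(C)(C)C)C(=O)OC(C)(C)C)[C@H](O[Si](C)(C)C(C)(C)C)[C@H]1OCc3ccc(OC)cc3 | intermediate
23 | C7 alkylidene malonate (C7=C11) | COC(=O)[C@@]1([C@H](OS(C)(=O)=O)CC/C(CO[Si](c2ccccc2)(c2ccccc2)C(C)(C)C)=C\I)C(=O)C(=C(C(=O)OC(C)(C)C)C(=O)OC(C)(C)C)[C@H](O[Si](C)(C)C(C)(C)C)[C@H]1OCc3ccc(OC)cc3 | intermediate
24 | C7 malonate, malonyl cis to C8–OTBS | COC(=O)[C@@]1([C@H](OS(C)(=O)=O)CC/C(CO[Si](c2ccccc2)(c2ccccc2)C(C)(C)C)=C\I)C(=O)[C@H](C(C(=O)OC(C)(C)C)C(=O)OC(C)(C)C)[C@H](O[Si](C)(C)C(C)(C)C)[C@H]1OCc3ccc(OC)cc3 | intermediate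
25 | key-step precursor: cis-fused 6-hydroxy-1-mesyloxy hydroazulene C10 methyl ester; C4=C5 in the seven-membered ring; C7 malonate, C8–OTBS, C9–OPMB, C15–OTBDPS | COC(=O)[C@@]12[C@H](OS(C)(=O)=O)CC/C(CO[Si](c3ccccc3)(c3ccccc3)C(C)(C)C)=C\[C@]1(O)[C@H](C(C(=O)OC(C)(C)C)C(=O)OC(C)(C)C)[C@H](O[Si](C)(C)C(C)(C)C)[C@H]2OCc3ccc(OC)cc3 | intermediate
26 | key-step product: ten-membered 1(10),4-dien-6-one; C2 cis to C9 and C3 cis to C6 on the ring | O=C1/C=C(/CO[Si](c2ccccc2)(c2ccccc2)C(C)(C)C)CC/C=C(/C(=O)OC)[C@H](OCc2ccc(OC)cc2)[C@@H](O[Si](C)(C)C(C)(C)C)[C@H]1C(C(=O)OC(C)(C)C)C(=O)OC(C)(C)C | intermediate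
27 | (6R)-allylic alcohol | O[C@@H]1/C=C(/CO[Si](c2ccccc2)(c2ccccc2)C(C)(C)C)CC/C=C(/C(=O)OC)[C@H](OCc2ccc(OC)cc2)[C@@H](O[Si](C)(C)C(C)(C)C)[C@H]1C(C(=O)OC(C)(C)C)C(=O)OC(C)(C)C | intermediate
28 | hydroxy malonic acid | O[C@@H]1/C=C(/CO[Si](c2ccccc2)(c2ccccc2)C(C)(C)C)CC/C=C(/C(=O)OC)[C@H](OCc2ccc(OC)cc2)[C@@H](O[Si](C)(C)C(C)(C)C)[C@H]1C(C(=O)O)C(=O)O | intermediate
29 | trans-fused 6,12-lactone with C11–CO2H (C11 epimerisable; drawn trans) | OC(=O)[C@@H]1C(=O)O[C@@H]2/C=C(/CO[Si](c3ccccc3)(c3ccccc3)C(C)(C)C)CC/C=C(/C(=O)OC)[C@H](OCc3ccc(OC)cc3)[C@@H](O[Si](C)(C)C(C)(C)C)[C@@H]12 | intermediate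
30 | α-methylene lactone; O9 PMB, O8 TBS, O15 TBDPS | C=C1C(=O)O[C@@H]2/C=C(/CO[Si](c3ccccc3)(c3ccccc3)C(C)(C)C)CC/C=C(/C(=O)OC)[C@H](OCc3ccc(OC)cc3)[C@@H](O[Si](C)(C)C(C)(C)C)[C@@H]12 | intermediate
31 | C8 alcohol | C=C1C(=O)O[C@@H]2/C=C(/CO[Si](c3ccccc3)(c3ccccc3)C(C)(C)C)CC/C=C(/C(=O)OC)[C@H](OCc3ccc(OC)cc3)[C@@H](O)[C@@H]12 | intermediate
32 | C8 isobutyrate | C=C1C(=O)O[C@@H]2/C=C(/CO[Si](c3ccccc3)(c3ccccc3)C(C)(C)C)CC/C=C(/C(=O)OC)[C@H](OCc3ccc(OC)cc3)[C@@H](OC(=O)C(C)C)[C@@H]12 | intermediate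
33 | C9 alcohol | C=C1C(=O)O[C@@H]2/C=C(/CO[Si](c3ccccc3)(c3ccccc3)C(C)(C)C)CC/C=C(/C(=O)OC)[C@H](O)[C@@H](OC(=O)C(C)C)[C@@H]12 | intermediate
34 | C9 acetate, O15 TBDPS | C=C1C(=O)O[C@@H]2/C=C(/CO[Si](c3ccccc3)(c3ccccc3)C(C)(C)C)CC/C=C(/C(=O)OC)[C@H](OC(C)=O)[C@@H](OC(=O)C(C)C)[C@@H]12 | intermediate
35 | CNP0242134.2: (6R,7S,8S,9S) 6,12-lactone with 8-isobutyrate, 9-acetate, C14 methyl ester, 15-OH | C=C1C(=O)O[C@@H]2/C=C(/CO)CC/C=C(/C(=O)OC)[C@H](OC(C)=O)[C@@H](OC(=O)C(C)C)[C@@H]12 | target

Total step count: 24. Longest linear sequence: 21 steps (steps 4–24, from diethyl L-tartrate); aldehyde 7 is made in 3 steps and joins in step 11.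

Steps most likely to fail

Step 15. The alkenylchromium may add too slowly to the crowded C6 ketone (quaternary C10 on one side, the C7 malonate on the other), so that protodeiodination takes over. Fallback: the order of ring formation is inverted. Starting from ketone 24, NaBH4 (MeOH, −20 °C) gives cyclopentanol F1 (either C6 epimer serves). KN(SiMe3)2 (2 equiv, THF, −78 → 0 °C) then fragments this 1,3-hydroxy mesylate at the monocyclic stage, with the same antiperiplanar requirement and therefore the same C1=C10 geometry, to the open-chain enoate aldehyde F2. A Nozaki–Hiyama–Kishi macrocyclisation (CrCl2, NiCl2, DMSO, high dilution) onto the aldehyde closes C5–C6 and rejoins the route at allylic alcohol 27.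

Step 16. The alkoxide may open by a stepwise retro-aldol path to a C10 ester enolate, which would lose the geometric control, or the malonate anion may attack across the ring. Fallback: a radical fragmentation that needs no alkoxide. From 25, PhI(OAc)2 and I2 under visible light (CH2Cl2, 23 °C) generate the C6 alkoxy radical, whose β-scission of C6–C10 gives the ten-membered ketone as the tertiary α-iodo ester F3 (C10 epimers). Zn dust (AcOH/THF) then eliminates iodide and mesylate to the enoate and returns to 26, with geometry under thermodynamic rather than stereospecific control.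

Step 17. Hydride may be delivered to the other face of C6, giving the epimer that would close a cis-lactone. Fallback: Mitsunobu inversion. The epimeric alcohol F4 is treated with 4-nitrobenzoic acid, PPh3 and DIAD (THF, 0 °C) to give the inverted ester F5, and K2CO3 in MeOH releases 27.

Further compounds
F1 | step 15 | cyclopentanol (C6 alcohol of 24; expected major epimer drawn) | COC(=O)[C@@]1([C@H](OS(C)(=O)=O)CC/C(CO[Si](c2ccccc2)(c2ccccc2)C(C)(C)C)=C\I)[C@H](O)[C@H](C(C(=O)OC(C)(C)C)C(=O)OC(C)(C)C)[C@H](O[Si](C)(C)C(C)(C)C)[C@H]1OCc3ccc(OC)cc3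
F2 | step 15 | open-chain enoate aldehyde (C6 aldehyde; C1=C10 with C2 cis to C9) | I/C=C(/CO[Si](c1ccccc1)(c1ccccc1)C(C)(C)C)CC/C=C(/C(=O)OC)[C@H](OCc1ccc(OC)cc1)[C@@H](O[Si](C)(C)C(C)(C)C)[C@H](C=O)C(C(=O)OC(C)(C)C)C(=O)OC(C)(C)C
F3 | step 16 | ten-membered 6-ketone with C10 iodide and C1 mesylate (C10 epimers) | O=C1/C=C(/CO[Si](c2ccccc2)(c2ccccc2)C(C)(C)C)CC[C@@H](OS(C)(=O)=O)C(I)(C(=O)OC)[C@H](OCc2ccc(OC)cc2)[C@@H](O[Si](C)(C)C(C)(C)C)[C@H]1C(C(=O)OC(C)(C)C)C(=O)OC(C)(C)C
F4 | step 17 | (6S)-allylic alcohol (C6 epimer of 27) | O[C@H]1/C=C(/CO[Si](c2ccccc2)(c2ccccc2)C(C)(C)C)CC/C=C(/C(=O)OC)[C@H](OCc2ccc(OC)cc2)[C@@H](O[Si](C)(C)C(C)(C)C)[C@H]1C(C(=O)OC(C)(C)C)C(=O)OC(C)(C)C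
F5 | step 17 | (6R)-4-nitrobenzoate of 27 | O=C(O[C@@H]1/C=C(/CO[Si](c2ccccc2)(c2ccccc2)C(C)(C)C)CC/C=C(/C(=O)OC)[C@H](OCc2ccc(OC)cc2)[C@@H](O[Si](C)(C)C(C)(C)C)[C@H]1C(C(=O)OC(C)(C)C)C(=O)OC(C)(C)C)c1ccc(cc1)[N+](=O)[O-]
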